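**Plan**

- Locants (bookkeeping only): ring C6 (lactone O–CH), C7 (ring fusion), C8 (CH–O-tigloyl), C9 (CH2), C10 (C(CH3)OH, methyl C14), C1, C2 (CH2CH2), C3 (CH–OH), C4 (C–CH3, methyl C15)=C5; lactone C11 (α-carbon), C12 (C=O), C13 (=CH2).
- Retrosynthesis cuts, in order: the C8–O tiglate and the C11=C13 methylene; the C12–O6 lactone bond, C6–H and C10–O (hydration of a C1=C10 alkene); C7–C11 (enolate alkylation); then C8–C9, with C1 rejoined to C6.
- Enabling feature: C9–C10 and C7–C8 flank the C1/C6 pair, so joining C1 to C6 contracts the ten-membered ring to a cyclohexene C1–C2–C3–C4=C5–C6 that already holds the Z-C4=C5 alkene, the C4 methyl and the C3 oxygen. C9=C10 is then an isopropenyl group on C1 and C7=C8 an (E)-enol ether on the C6 carbinol, i.e. a 3-oxido-hexa-1,5-diene with termini C9 and C8.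
- Forward: (S)-carvone gives the six-membered enone; a C7–C8 alkynyl ether is added and trans-reduced; an anionic oxy-Cope ring expansion closes the ten-membered ring at C8–C9 with in-flask alkylation at C7; C1=C10 is hydrated, C6 reduced and the γ-lactone closed; then methylenation, tigloylation and desilylation.
- Stereochemistry: the carvone centre (C1) sets C3 (anti epoxidation, Wharton transposition) and, through the chair transition state, C8; C7 comes from enolate alkylation anti to the new C8–C9 bond, C10 from anti bromohydrin opening, C6 from hydride delivery anti to the C7–C8 bond; 4Z is carried from the cyclohexene.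

Key step: step 8

Remark: the 1,2-addition in step 6 is assumed to occur anti to the neighbouring isopropenyl group; this carbinol centre becomes sp2 in step 8.

**Route**

Step 1
Reactants: 1 (S)-carvone
Product: 2 (1S,4S,6S)-1-methyl-4-(prop-1-en-2-yl)-7-oxabicyclo[4.1.0]heptan-2-one
Conditions: 30% H2O2, NaOH (cat.), MeOH, 0 °C
Reagents that add atoms: hydrogen peroxide, OO
Why: Weitz–Scheffer nucleophilic epoxidation of the enone should place the epoxide anti to the isopropenyl-bearing carbon (this fixes the future C3 oxygen), the isolated isopropenyl alkene being inert to hydroperoxide anion.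

Step 2
Reactants: 2 carvone epoxide
Product: 4 (1S,5R)-2-methyl-5-(prop-1-en-2-yl)cyclohex-2-en-1-ol (trans-carveol), via epoxy hydrazone 3 (not isolated)
Conditions: N2H4·H2O, AcOH (cat.), MeOH, 0 °C → rt
Reagents that add atoms: none
Why: Wharton transposition: the epoxy hydrazone collapses with loss of N2 to the allylic alcohol, the C–O bond at the former β-carbon being retained, so the hydroxyl (future C3–OH) should stay trans to the isopropenyl group.

Step 3
Reactants: 4 trans-carveol
Product: 5 tert-butyldimethylsilyl ether of 4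
Conditions: TBSCl, imidazole, DMF, rt
Reagents that add atoms: tert-butyldimethylsilyl chloride, CC(C)(C)[Si](C)(C)Cl
Why: Routine silylation of the secondary allylic alcohol; the silyl ether should survive the chromium oxidation, organolithium, KH, hydride and DDQ steps and is removed last; no stereocentre is touched.

Step 4
Reactants: 5 silyl ether
Product: 6 (4S,6R)-4-[(tert-butyldimethylsilyl)oxy]-3-methyl-6-(prop-1-en-2-yl)cyclohex-2-en-1-one
Conditions: CrO3, 3,5-dimethylpyrazole, CH2Cl2, −20 °C
Reagents that add atoms: CrO3, O=[Cr](=O)=O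
Why: Allylic C–H oxidation by the CrO3–3,5-dimethylpyrazole complex should convert the only ring allylic methylene (C6) into the ketone, the other ring allylic carbon being a silyloxy methine and the ring alkene being more electron-rich than the isopropenyl group; C1 and C3 are not affected under these non-basic conditions.

Step 5
Reactants: 7 4-methoxybenzyl alcohol; 8 trichloroethylene
Product: 9 1-({[(E)-1,2-dichloroethenyl]oxy}methyl)-4-methoxybenzene
Conditions: KH, THF, 0 °C; then 8, −50 °C → rt
Reagents that add atoms: none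
Why: The potassium alkoxide adds to dichloroacetylene formed in the flask from trichloroethylene (elimination–addition), the standard entry to 1,2-dichlorovinyl ethers as precursors of metalated alkynyl ethers; no stereocentre is formed.

Step 6
Reactants: 9 dichlorovinyl ether; 6 enone
Product: 11 (1R,4S,6R)-4-[(tert-butyldimethylsilyl)oxy]-1-{[(4-methoxybenzyl)oxy]ethynyl}-3-methyl-6-(prop-1-en-2-yl)cyclohex-2-en-1-ol, via lithium alkoxyacetylide 10 (not isolated)
Conditions: 9, n-BuLi (2.2 equiv), THF, −78 → −40 °C; CeCl3, −78 °C; then 6, −78 °C; aq NaHCO3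
Reagents that add atoms: none
Why: Dehydrochlorination and Cl/Li exchange of 9 give the lithium alkynyl ether, which as its cerium reagent (to suppress enolisation at the doubly activated C1–H) should add 1,2 to the enone from the face anti to the adjacent isopropenyl group, placing the two unsaturated arms trans; acetylide addition to a ketone.

Step 7
Reactants: 11 alkynyl ether carbinol
Product: 12 (1R,4S,6R)-4-[(tert-butyldimethylsilyl)oxy]-1-{(E)-2-[(4-methoxybenzyl)oxy]ethenyl}-3-methyl-6-(prop-1-en-2-yl)cyclohex-2-en-1-ol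
Conditions: LiAlH4, THF, 0 °C → rt; Rochelle salt work-up
Reagents that add atoms: none
Why: Alkoxide-directed trans-hydroalumination of the propargylic alcohol and protonolysis should give only the (E)-enol ether, which is needed for C8 and cannot be introduced directly because an (E)-2-alkoxyvinyl metal reagent eliminates metal alkoxide; LiAlH4 reduction of propargylic alcohols.

Step 8
Reactants: 12 (E)-enol ether carbinol
Product: 15 methyl 2-[(3S,7S,8R,1(10)E,4Z)-3-[(tert-butyldimethylsilyl)oxy]-8-[(4-methoxybenzyl)oxy]-4,10-dimethyl-6-oxocyclodeca-1(10),4-dien-7-yl]acetate (plan locants), via potassium alkoxide 13 (not isolated), via potassium enolate 14 (not isolated)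
Conditions: KH, 18-crown-6, THF, 0 °C → rt; then BrCH2CO2Me, −78 → −40 °C; aq NH4Cl
Reagents that add atoms: methyl bromoacetate, COC(=O)CBr
Why: KH/18-crown-6 gives the dissociated alkoxide 13, whose 3-oxido-hexa-1,5-diene array C9=C10–C1–C6(O−)–C7=C8 should undergo a charge-accelerated [3,3]-sigmatropic shift through a chair in which C9 bonds to C8 as the C1–C6 bond breaks, and the resulting enolate 14 is C-alkylated at C7 by methyl bromoacetate. The closest known reaction type is the anionic oxy-Cope ring expansion of trans-1,2-dialkenylcyclohexanols to cyclodec-5-enones, including enol ether termini (aldol-type products) and alkylation of the enolate in the same flask. The ten-membered ring is closed by suprafacial sigmatropic bond formation inside a six-membered chair array while the six-membered ring opens (a four-atom ring expansion, not an end-to-end cyclisation), so no high dilution is needed. C8 is set by chirality transfer from C1: with the ring carbon C2 and the (E)-alkoxy group both equatorial on the chair, C9 can reach only one face of C8, giving 8R together with the E-C1=C10 alkene, and C7 is set by alkylation of the enolate on the face opposite the new C8–C9 bond, giving 7S; the Z-C4=C5 alkene is carried over from the cyclohexene. The step needs the shift through the two exocyclic arms rather than through the ring alkene C4=C5 (which would require a bridged boat array) or a [1,3] shift, and C-alkylation faster than β-elimination of the C8 alkoxide; the trans-diequatorial arms secure the first, and the nascent enolate, in which the C8–O bond lies in the nodal plane, together with the low alkylation temperature, secures the second.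

Step 9
Reactants: 15 cyclodecadienone ester
Product: 16 methyl 2-[(1S,3S,7S,8R,10R,4Z)-1-bromo-10-hydroxy-3-[(tert-butyldimethylsilyl)oxy]-8-[(4-methoxybenzyl)oxy]-4,10-dimethyl-6-oxocyclodec-4-en-7-yl]acetate (C10 has the target arrangement; it reads R only because of the bromine on C1)
Conditions: NBS, THF–H2O (4:1), 0 °C
Reagents that add atoms: N-bromosuccinimide, O=C1CCC(=O)N1Br; water, O
Why: Markovnikov anti halohydrin formation: NBS should attack only the electron-rich E-C1=C10 alkene (C4=C5 is deactivated as an enone) on its exposed outer face, and the bromonium ion is opened at the tertiary C10 from the ring-interior face by water, directly or relayed through the transannular C6 carbonyl oxygen as a hemiketal, which sets C10 as in the target.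

Step 10
Reactants: 16 bromohydrin
Product: 17 methyl 2-[(3S,7S,8R,10S,4Z)-10-hydroxy-3-[(tert-butyldimethylsilyl)oxy]-8-[(4-methoxybenzyl)oxy]-4,10-dimethyl-6-oxocyclodec-4-en-7-yl]acetate
Conditions: Bu3SnH, AIBN (cat.), PhH, 80 °C
Reagents that add atoms: none
Why: Radical chain dehalogenation should remove the secondary bromide at C1 (which becomes CH2) without affecting the tertiary alcohol, enone, ester or ethers; no stereocentre is formed.

Step 11
Reactants: 17 hydroxy enone ester
Product: 19 (3S,6R,7S,8R,10S,4Z)-γ-lactone (C12–O6, cis-fused at C6/C7, C11 = CH2) with 10-hydroxy, 3-[(tert-butyldimethylsilyl)oxy] and 8-[(4-methoxybenzyl)oxy] groups, via hydroxy ester 18 (not isolated)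
Conditions: NaBH4, CeCl3·7H2O, MeOH, −40 °C; then PPTS (cat.), CH2Cl2, rt
Reagents that add atoms: none
Why: Luche 1,2-reduction of the enone: hydride should enter anti to the C7–C8 ring bond (Felkin–Anh sense, ring-exterior face), giving the 6R alcohol whose hydroxyl is cis to the C7 acetate arm, and mild acid then closes the cis-fused γ-lactone with loss of methanol.

Step 12
Reactants: 19 lactone
Product: 22 11(13)-methylene lactone (3S,6R,7S,8R,10S,4Z), 3-silyl ether, 8-(4-methoxybenzyl) ether, via Mannich base 20 (not isolated), via methiodide 21 (not isolated)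
Conditions: LiN(i-Pr)2 (3 equiv), THF, −78 °C; CH2=NMe2 I, −78 → 0 °C; MeI, MeOH, rt; NaHCO3 (aq), CH2Cl2, rt
Reagents that add atoms: N,N-dimethylmethyleneiminium iodide (Eschenmoser's salt), C=[N+](C)C.[I-]
Why: The lactone enolate (the tertiary hydroxyl carried as its lithium alkoxide) is aminomethylated by Eschenmoser's salt, and quaternisation followed by mild base eliminates trimethylamine to the α-methylene lactone; C7 carries no acidic hydrogen towards this enolate, so no stereocentre is at risk.

Step 13
Reactants: 22 methylene lactone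
Product: 23 8-hydroxy 11(13)-methylene lactone, 3-silyl ether
Conditions: DDQ, CH2Cl2–pH 7 buffer, 0 °C → rt
Reagents that add atoms: none
Why: Oxidative cleavage of the 4-methoxybenzyl ether by DDQ (hydride abstraction, hydrolysis of the oxocarbenium ion) under neutral conditions should free the C8 hydroxyl without translactonisation and leave the silyl ether, tertiary alcohol and both alkenes intact.

Step 14
Reactants: 23 C8 alcohol
Product: 24 8-O-tigloyl 3-O-silyl lactone
Conditions: tigloyl chloride, Et3N, DMAP, CH2Cl2, 0 °C → rt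
Reagents that add atoms: tigloyl chloride [(E)-2-methylbut-2-enoyl chloride], C/C=C(\C)C(Cl)=O
Why: DMAP-catalysed acylation should esterify only the secondary C8 hydroxyl (the tertiary C10 hydroxyl is inert), and the acid chloride brings the thermodynamically stable E (tiglate) geometry.

Step 15
Reactants: 24 silyl ether
Product: 25 target, (3S,6R,7S,8R,10S,4Z)
Conditions: HF·pyridine, pyridine, THF, 0 °C → rt
Reagents that add atoms: none
Why: Buffered acidic fluoride should cleave the allylic silyl ether without conjugate addition to the α-methylene lactone or acyl migration, releasing the target.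

**Compound list**

1 | (S)-carvone, (5S)-2-methyl-5-(prop-1-en-2-yl)cyclohex-2-en-1-one | O=C1C(C)=CC[C@H](C(C)=C)C1 | starting material
2 | (1S,4S,6S)-1-methyl-4-(prop-1-en-2-yl)-7-oxabicyclo[4.1.0]heptan-2-one | O=C1[C@@]2(C)O[C@H]2C[C@H](C(C)=C)C1 | intermediate
3 | hydrazone of 2 | NN=C1[C@@]2(C)O[C@H]2C[C@H](C(C)=C)C1 | intermediate
4 | (1S,5R)-2-methyl-5-(prop-1-en-2-yl)cyclohex-2-en-1-ol | C1=C(C)[C@@H](O)C[C@H](C(C)=C)C1 | intermediate
5 | tert-butyl(dimethyl){[(1S,5R)-2-methyl-5-(prop-1-en-2-yl)cyclohex-2-en-1-yl]oxy}silane | C1=C(C)[C@@H](O[Si](C)(C)C(C)(C)C)C[C@H](C(C)=C)C1 | intermediate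
6 | (4S,6R)-4-[(tert-butyldimethylsilyl)oxy]-3-methyl-6-(prop-1-en-2-yl)cyclohex-2-en-1-one | O=C1C=C(C)[C@@H](O[Si](C)(C)C(C)(C)C)C[C@@H]1C(C)=C | intermediate
7 | 4-methoxybenzyl alcohol | COc1ccc(CO)cc1 | starting material
8 | trichloroethylene | ClC=C(Cl)Cl | starting material
9 | 1-({[(E)-1,2-dichloroethenyl]oxy}methyl)-4-methoxybenzene | COc1ccc(CO/C(Cl)=C\Cl)cc1 | intermediate
10 | lithium 2-[(4-methoxybenzyl)oxy]ethynide | [Li]C#COCc1ccc(OC)cc1 | intermediate
11 | (1R,4S,6R)-4-[(tert-butyldimethylsilyl)oxy]-1-{[(4-methoxybenzyl)oxy]ethynyl}-3-methyl-6-(prop-1-en-2-yl)cyclohex-2-en-1-ol | O[C@]1(C#COCc2ccc(OC)cc2)C=C(C)[C@@H](O[Si](C)(C)C(C)(C)C)C[C@@H]1C(C)=C | intermediate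
12 | (1R,4S,6R)-4-[(tert-butyldimethylsilyl)oxy]-1-{(E)-2-[(4-methoxybenzyl)oxy]ethenyl}-3-methyl-6-(prop-1-en-2-yl)cyclohex-2-en-1-ol | O[C@]1(/C=C/OCc2ccc(OC)cc2)C=C(C)[C@@H](O[Si](C)(C)C(C)(C)C)C[C@@H]1C(C)=C | intermediate
13 | potassium alkoxide of 12 | [K+].[O-][C@]1(/C=C/OCc2ccc(OC)cc2)C=C(C)[C@@H](O[Si](C)(C)C(C)(C)C)C[C@@H]1C(C)=C | intermediate
14 | potassium C6=C7 enolate of the (3S,8R,1(10)E,4Z)-cyclodecadienone | [K+].C1/C(C)=C/C[C@H](O[Si](C)(C)C(C)(C)C)/C(C)=C\C([O-])=C\[C@@H]1OCc2ccc(OC)cc2 | intermediate
15 | methyl 2-[(3S,7S,8R,1(10)E,4Z)-3-silyloxy-8-(4-methoxybenzyloxy)-4,10-dimethyl-6-oxocyclodeca-1(10),4-dien-7-yl]acetate | C1/C(C)=C/C[C@H](O[Si](C)(C)C(C)(C)C)/C(C)=C\C(=O)[C@@H](CC(=O)OC)[C@@H]1OCc2ccc(OC)cc2 | intermediate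
16 | (1S,3S,7S,8R,10R,4Z)-1-bromo-10-hydroxy keto ester | C1[C@@](C)(O)[C@@H](Br)C[C@H](O[Si](C)(C)C(C)(C)C)/C(C)=C\C(=O)[C@@H](CC(=O)OC)[C@@H]1OCc2ccc(OC)cc2 | intermediate
17 | (3S,7S,8R,10S,4Z)-10-hydroxy keto ester | C1[C@@](C)(O)CC[C@H](O[Si](C)(C)C(C)(C)C)/C(C)=C\C(=O)[C@@H](CC(=O)OC)[C@@H]1OCc2ccc(OC)cc2 | intermediate
18 | (3S,6R,7R,8R,10S,4Z)-6,10-dihydroxy ester (C7 reads R by priority change only) | C1[C@@](C)(O)CC[C@H](O[Si](C)(C)C(C)(C)C)/C(C)=C\[C@@H](O)[C@@H](CC(=O)OC)[C@@H]1OCc2ccc(OC)cc2 | intermediate
19 | (3S,6R,7S,8R,10S,4Z)-10-hydroxy-3-silyloxy-8-(4-methoxybenzyloxy) γ-lactone, C11 = CH2 | C1C(=O)O[C@@H]2/C=C(/C)[C@@H](O[Si](C)(C)C(C)(C)C)CC[C@](C)(O)C[C@@H](OCc3ccc(OC)cc3)[C@H]12 | intermediate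
20 | 11-[(dimethylamino)methyl] derivative of 19 (C11 configuration inconsequential) | CN(C)CC1C(=O)O[C@@H]2/C=C(/C)[C@@H](O[Si](C)(C)C(C)(C)C)CC[C@](C)(O)C[C@@H](OCc3ccc(OC)cc3)[C@H]12 | intermediate
21 | trimethylammonium iodide of 20 | [I-].C[N+](C)(C)CC1C(=O)O[C@@H]2/C=C(/C)[C@@H](O[Si](C)(C)C(C)(C)C)CC[C@](C)(O)C[C@@H](OCc3ccc(OC)cc3)[C@H]12 | intermediate
22 | 11(13)-methylene lactone, 3-silyl ether, 8-(4-methoxybenzyl) ether | C=C1C(=O)O[C@@H]2/C=C(/C)[C@@H](O[Si](C)(C)C(C)(C)C)CC[C@](C)(O)C[C@@H](OCc3ccc(OC)cc3)[C@H]12 | intermediate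
23 | 8-hydroxy 11(13)-methylene lactone, 3-silyl ether | C=C1C(=O)O[C@@H]2/C=C(/C)[C@@H](O[Si](C)(C)C(C)(C)C)CC[C@](C)(O)C[C@@H](O)[C@H]12 | intermediate
24 | 8-O-tigloyl 11(13)-methylene lactone, 3-silyl ether | C=C1C(=O)O[C@@H]2/C=C(/C)[C@@H](O[Si](C)(C)C(C)(C)C)CC[C@](C)(O)C[C@@H](OC(=O)/C(C)=C/C)[C@H]12 | intermediate
25 | CNP0137971.1, (3S,6R,7S,8R,10S,4Z)-3,10-dihydroxy-8-tigloyloxy 11(13)-methylene 12,6-lactone | C=C1C(=O)O[C@@H]2/C=C(/C)[C@@H](O)CC[C@](C)(O)C[C@@H](OC(=O)/C(C)=C/C)[C@H]12 | target

**Step count**

Total: 15 steps. Longest linear sequence: 14 steps (from 1 through steps 1–4 and 6–15; step 5 is the side branch).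

**Steps most likely to fail**

Step 8. The C8 4-methoxybenzyloxy group may be lost by β-elimination from the potassium enolate, or proton transfer between alkylated ketone and unreacted enolate may compete because C-alkylation of the hindered enolate is slow. The fallback sets out from 12: the rearrangement is run in the same way, but enolate 14 is silylated on oxygen with Me3SiCl at −78 °C (fast and irreversible) to give the trimethylsilyl enol ether F1. The acetate arm is then attached under neutral radical conditions (methyl iodoacetate, Et3B/air, iodine-atom-transfer addition to the enol silane and loss of Me3SiI), which comes back to the route at 15.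

Step 9. Bromine may be delivered to the other face of the C1=C10 alkene after a ring flip, which would give the C10 epimer, or the bromonium ion may be captured transannularly by the C4=C5 alkene. The fallback sets out from 15: concerted epoxidation with mCPBA (no cationic intermediate) gives the 1,10-epoxide F2, PhSeNa (from PhSeSePh and NaBH4, EtOH) opens it by SN2 attack at the secondary C1 to the β-hydroxy selenide F3, and Bu3SnH/AIBN removes selenium, which comes back to the route at 17. This sequence leaves the C10 oxygen on the alkene face first attacked, the opposite sense to the bromohydrin route, so whichever face proves exposed, one of the two sequences should give 10S; F2 and F3 are drawn for that case.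

Step 4. Hydrogen abstraction may occur at the tertiary allylic C–H next to the isopropenyl group or at the silyloxy-bearing carbon, giving regioisomeric oxidation products. The fallback sets out from 5: mCPBA epoxidises the trisubstituted ring alkene in preference to the isopropenyl group to give the epoxide F4, PhSeNa opens it at the secondary carbon to the hydroxy selenide F5, and H2O2 brings about selenoxide elimination away from the carbinol to the tertiary allylic alcohol F6. Oxidative 1,3-transposition with C5H5NH[CrO3Cl] then comes back to the route at 6.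

**Further compounds**

F1 | step 8 | trimethylsilyl enol ether (C6=C7) of the (3S,8R,1(10)E,4Z)-cyclodecadienone | C1/C(C)=C/C[C@H](O[Si](C)(C)C(C)(C)C)/C(C)=C\C(O[Si](C)(C)C)=C\[C@@H]1OCc2ccc(OC)cc2
F2 | step 9 | (1R,10R)-1,10-epoxide of 15 | C1[C@@]2(C)O[C@@H]2C[C@H](O[Si](C)(C)C(C)(C)C)/C(C)=C\C(=O)[C@@H](CC(=O)OC)[C@@H]1OCc3ccc(OC)cc3
F3 | step 9 | (1S,10R)-10-hydroxy-1-(phenylselanyl) keto ester | C1[C@@](C)(O)[C@@H]([Se]c2ccccc2)C[C@H](O[Si](C)(C)C(C)(C)C)/C(C)=C\C(=O)[C@@H](CC(=O)OC)[C@@H]1OCc3ccc(OC)cc3
F4 | step 4 | ring epoxide of 5 (epoxide anti to the silyloxy group) | C[C@]12O[C@H]1C[C@@H](C(C)=C)C[C@@H]2O[Si](C)(C)C(C)(C)C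
F5 | step 4 | tertiary alcohol with vicinal phenylselanyl group from F4 | C[C@]1(O)[C@H]([Se]c2ccccc2)C[C@@H](C(C)=C)C[C@@H]1O[Si](C)(C)C(C)(C)C
F6 | step 4 | 6-[(tert-butyldimethylsilyl)oxy]-1-methyl-4-(prop-1-en-2-yl)cyclohex-2-en-1-ol | C[C@]1(O)C=C[C@@H](C(C)=C)C[C@@H]1O[Si](C)(C)C(C)(C)C
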